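The route rests on forming the C4–C5 bond of ring A by a [3,3] shift inside a six-membered lactone. The silyl ketene acetal of lactone 15 (C6 carbonyl, C5, C10, C1, C2, ring oxygen) contracts through a tether-enforced boat to cyclohexene acid 18. One operation closes ring A and sets quaternary C4 (CH3, CH2O) and C5–H beside quaternary C10, the feature of ring A that the step exploits. Precursor 15 is a δ-lactone with methyl and allyl on C10, allyl cis to a (Z)-CH=C(CH3)CH2OSi arm on C2. Ring B then follows by aldol condensation onto C6, C9 alkylation and adjustment at C6 and C8; the diene comes last.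

Key step: step 10

Remark on numbering: labdane locants are used (ring A C1–C5, C10; ring B C5–C10; C18 = CH2O on C4, C19 = CH3 on C4, C20 = CH3 on C10, C17 = carbon on C8, C11–C16 = chain on C9). "H5 face" and "C20 face" name the two faces of the trans-decalin.
Remark on structure: the arm on C2 of 15 is a (Z)-3-silyloxy-2-methylprop-1-enyl group, with the methyl on the distal alkene carbon (future C4); only this constitution can give quaternary C4.
Assumption: (S)-Tol-BINAP is taken to give the (R)-carbinol in step 5; if the sense of induction is the opposite, the (R)-ligand is used.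
Assumption: 4-methylfuran-2(5H)-one and 4-(trimethylsilyl)but-3-yn-1-ol are bought.

Step 1
Reactants: 1 4-methylfuran-2(5H)-one
Product: 2 (Z)-4-hydroxy-N-methoxy-N,3-dimethylbut-2-enamide
Conditions: MeNH(OMe)·HCl, Me3Al, CH2Cl2, 0 °C → rt
Reagents that add atoms: N,O-dimethylhydroxylamine hydrochloride, CNOC.Cl
Why: Weinreb aminolysis of the butenolide by the aluminium amide opens the ring and leaves the formerly endocyclic alkene Z, so CH2OH stays cis to the carbonyl group.

Step 2
Reactants: 2 (Z)-hydroxy Weinreb amide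
Product: 3 (Z)-4-(tert-butyldimethylsilyloxy)-N-methoxy-N,3-dimethylbut-2-enamide
Conditions: tBuMe2SiCl, imidazole, DMF, 0 °C → rt
Reagents that add atoms: tert-butyldimethylsilyl chloride, CC(C)(C)[Si](C)(C)Cl
Why: Imidazole-promoted silylation of the primary alcohol, done at once so that the hydroxy amide cannot close back to the lactone.

Step 3
Reactants: 3 silylated Weinreb amide
Product: 4 (Z)-4-(tert-butyldimethylsilyloxy)-3-methylbut-2-enal
Conditions: iBu2AlH, THF, −78 °C; aq. sodium potassium tartrate
Reagents that add atoms: none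
Why: Weinreb amide reduction stops at the chelated aluminium hemiaminal and releases the aldehyde only on neutral work-up, which should keep the Z geometry.

Step 4
Reactants: 5 2,2,6-trimethyl-4H-1,3-dioxin-4-one
Product: 6 2,2-dimethyl-6-methylidene-4-(trimethylsilyloxy)-6H-1,3-dioxine
Conditions: LiN(iPr)2, Me3SiCl, THF, −78 °C
Reagents that add atoms: chlorotrimethylsilane, C[Si](C)(C)Cl
Why: Deprotonation at the 6-methyl group and O-silylation give the silyl dienol ether, a vinylogous ketene acetal for Mukaiyama aldol chemistry.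

Step 5
Reactants: 4 (Z)-enal; 6 silyl dienol ether
Product: 8 6-[(2R,3Z)-5-(tert-butyldimethylsilyloxy)-2-hydroxy-4-methylpent-3-enyl]-2,2-dimethyl-4H-1,3-dioxin-4-one, via trimethylsilyl ether 7 (not isolated)
Conditions: Cu(OTf)2 (cat.), (S)-Tol-BINAP (cat.), Bu4N[Ph3SiF2] (cat.), THF, −78 °C; then 1 M HCl, THF, 0 °C
Reagents that add atoms: none
Why: Copper-catalysed asymmetric vinylogous Mukaiyama aldol addition, in which the bisphosphine-bound copper dienolate attacks one enantioface of the aldehyde through its γ-carbon and sets the C2 carbinol as R; brief acid removes only the O-SiMe3 group.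

Step 6
Reactants: 8 aldol adduct
Product: 10 (6R)-6-[(1Z)-3-(tert-butyldimethylsilyloxy)-2-methylprop-1-enyl]oxane-2,4-dione, via acylketene 9 (not isolated)
Conditions: PhMe, 110 °C, high dilution
Reagents that add atoms: none
Why: Thermal retro-[4+2] of the dioxinone expels acetone and the acylketene is trapped by the δ-hydroxyl group to give the β-keto-δ-lactone without touching C2.

Step 7
Reactants: 10 β-keto lactone
Product: 11 (2R)-2-[(1Z)-3-(tert-butyldimethylsilyloxy)-2-methylprop-1-enyl]-6-oxo-3,6-dihydro-2H-pyran-4-yl trifluoromethanesulfonate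
Conditions: Tf2O, iPr2NEt, CH2Cl2, −78 °C
Reagents that add atoms: trifluoromethanesulfonic anhydride, O=S(=O)(OS(=O)(=O)C(F)(F)F)C(F)(F)F
Why: O-sulfonylation of the enol of the vinylogous acid gives the conjugated enol triflate at the future C10.

Step 8
Reactants: 11 enol triflate; 12 allyltributylstannane
Product: 13 (6R)-4-allyl-6-[(1Z)-3-(tert-butyldimethylsilyloxy)-2-methylprop-1-enyl]-5,6-dihydro-2H-pyran-2-one
Conditions: Pd(PPh3)4 (cat.), LiCl, THF, 60 °C
Reagents that add atoms: none
Why: Stille coupling of the electron-poor alkenyl triflate with the allylstannane under neutral conditions, which should keep the skipped diene out of conjugation.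

Step 9
Reactants: 13 4-allyl unsaturated lactone
Product: 15 (4R,6R)-4-allyl-6-[(1Z)-3-(tert-butyldimethylsilyloxy)-2-methylprop-1-enyl]-4-methyltetrahydro-2H-pyran-2-one, via trimethylsilyl ketene acetal 14 (not isolated)
Conditions: Me2CuLi (from MeLi and CuI), Me3SiCl, THF, −78 → −40 °C; then 1 M HCl, THF, 0 °C
Reagents that add atoms: lithium dimethylcuprate, [Li+].C[Cu-]C
Why: Silyl-chloride-accelerated Gilman conjugate addition, fast enough to outrun allylic displacement at the lactone C–O bond, delivers methyl axially to C10 on the face opposite the pseudo-equatorial C2 arm, so that allyl ends cis to the arm.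

Step 10
Reactants: 15 lactone (allyl cis to the Z-alkenyl arm)
Product: 18 (1S,2S,6R)-6-allyl-2-(tert-butyldimethylsilyloxymethyl)-2,6-dimethylcyclohex-3-ene-1-carboxylic acid, via silyl ketene acetal 16 (not isolated), via silyl ester 17 (not isolated)
Conditions: LiN(iPr)2, tBuMe2SiCl, DMPU, THF, −78 → 0 °C; then PhMe, 110 °C (sealed); then 1 M HCl, THF, 0 °C
Reagents that add atoms: none
Why: LiN(iPr)2 removes a C5 proton and the silyl chloride traps the enolate on oxygen as cyclic ketene acetal 16, which on heating undergoes a concerted suprafacial [3,3] sigmatropic shift (Ireland–Claisen) that forms C4–C5 and breaks C2–O, giving silyl ester 17 and, after hydrolysis, acid 18. The closest known reactions are the enolate Claisen ring contractions of alkenyl lactones and dioxanones and the thermal Claisen rearrangement of 2-alkenyl dihydropyrans. Ring A (C5, C4, C3, C2, C1, C10) closes through the new C4–C5 bond in a boat-shaped, bicyclo[2.2.2]octane-like array, because the two-atom tether C10–C1 joins C5 to C2 and excludes a chair. C5 is set by the lactone face that carries the arm: the bond forms on that face, so the allyl group (cis to the arm) ends cis to H5 and the C10 methyl trans to H5. C4 is set by alkene geometry: with C1 s-cis to C4 and suprafacial bonding, the Z-placed CH2OSi group ends on the H5 side (future equatorial C18) and the methyl on the C20 side. The step needs a single topography, which the tether enforces, and needs the Z-alkene and the cis lactone to survive, which neutral thermolysis in a non-polar solvent should secure.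

Step 11
Reactants: 18 acid
Product: 19 [(1S,2S,6R)-6-allyl-2-(tert-butyldimethylsilyloxymethyl)-2,6-dimethylcyclohex-3-en-1-yl]methanol
Conditions: LiAlH4, THF, 0 → 60 °C
Reagents that add atoms: none
Why: Hydride reduction of the hindered carboxylic acid through its aluminium carboxylate gives the primary alcohol; the silyl ether and both alkenes are inert.

Step 12
Reactants: 19 alcohol
Product: 20 (1S,2S,6R)-6-allyl-2-(tert-butyldimethylsilyloxymethyl)-2,6-dimethylcyclohex-3-ene-1-carbaldehyde
Conditions: Dess–Martin periodinane, NaHCO3, CH2Cl2, rt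
Reagents that add atoms: none
Why: Buffered Dess–Martin oxidation gives the C6 aldehyde without epimerising C5.

Step 13
Reactants: 20 aldehyde
Product: 21 (1S,2S,6S)-2-(tert-butyldimethylsilyloxymethyl)-2,6-dimethyl-6-(2-oxopropyl)cyclohex-3-ene-1-carbaldehyde
Conditions: PdCl2 (cat.), CuCl, O2 (1 atm), DMF/H2O, rt
Reagents that add atoms: water, O
Why: Tsuji–Wacker oxidation hydroxypalladates the terminal allyl alkene in the Markovnikov sense to the methyl ketone (C8, with C7 as its methyl), while the hindered ring alkene should not bind palladium.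

Step 14
Reactants: 21 keto aldehyde
Product: 22 (1S,2S,6S)-2-(tert-butyldimethylsilyloxymethyl)-2,6-dimethyl-6-(2-oxopropyl)cyclohexane-1-carbaldehyde
Conditions: H2 (1 atm), Pd/C, EtOAc, rt
Reagents that add atoms: none
Why: Heterogeneous hydrogenation saturates the cis-disubstituted C2=C3 alkene and leaves both carbonyl groups.

Step 15
Reactants: 22 saturated keto aldehyde
Product: 24 trans-fused enone (C6=C7, C8 ketone; CH2OSi on C4 on the H5 face), via aldol 23 (not isolated)
Conditions: KOH, MeOH, 0 °C → rt
Reagents that add atoms: none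
Why: Intramolecular aldol condensation, in which the methyl-ketone enolate (C7) is the only enolate that reaches a carbonyl through a six-membered ring, adds to C6 and the aldol dehydrates to the conjugated enone; the trans fusion follows from C5 and C10 as set in step 10.

Step 16
Reactants: 24 enone
Product: 25 6,7-epoxy-8-ketone (epoxide on the H5 face)
Conditions: H2O2 (30 % aq.), NaOH, MeOH, 0 °C
Reagents that add atoms: hydrogen peroxide, OO
Why: Weitz–Scheffer nucleophilic epoxidation: hydroperoxide adds to C6 on the H5 face, away from the axial C19 and C20 methyl groups, and the enolate closes the oxirane on that face, fixing the C6 oxygen cis to H5.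

Step 17
Reactants: 26 4-(trimethylsilyl)but-3-yn-1-ol
Product: 27 4-(trimethylsilyl)but-3-ynyl trifluoromethanesulfonate
Conditions: Tf2O, pyridine, CH2Cl2, −78 → −20 °C; used at once
Reagents that add atoms: trifluoromethanesulfonic anhydride, O=S(=O)(OS(=O)(=O)C(F)(F)F)C(F)(F)F
Why: O-sulfonylation of the primary alcohol gives an alkylating agent reactive enough to alkylate at −78 °C, where elimination to the enyne is slow.

Step 18
Reactants: 25 epoxy ketone; 27 alkynyl triflate
Product: 29 C9-alkylated epoxy ketone (chain on the H5 face, trans to C20), via lithium enolate 28 (not isolated)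
Conditions: LiN(iPr)2, THF, −78 °C; then 27, DMPU, −78 → −30 °C
Reagents that add atoms: none
Why: C9 is the only enolisable position of the epoxy ketone, and its lithium enolate is C-alkylated by the primary triflate (SN2); attack anti to the C20 methyl should give mainly the C9 epimer with the chain trans to C20, which step 19 corrects.

Step 19
Reactants: 29 alkylated epoxy ketone (chain trans to C20)
Product: 31 C9 epimer of 29 (chain on the C20 face, H9 on the H5 face), via potassium enolate 30 (not isolated)
Conditions: KN(SiMe3)2, THF, −78 → −20 °C; then AcOH, THF, −78 °C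
Reagents that add atoms: none
Why: Re-enolisation at C9 and kinetic protonation of the enolate: the proton enters axially on the face opposite the C20 methyl, which leaves the side chain equatorial and cis to C20, and the cold acidic quench prevents re-equilibration.

Step 20
Reactants: 31 epoxy ketone (chain cis to C20)
Product: 32 6-hydroxy-8-ketone (6-OH on the H5 face)
Conditions: SmI2, THF/MeOH, −78 °C
Reagents that add atoms: none
Why: SmI2 reductive opening of the α,β-epoxy ketone cleaves the C7–O bond by two single-electron transfers and the samarium enolate is protonated at C7; C6–O stays in place and C9 is not enolised.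

Step 21
Reactants: 32 β-hydroxy ketone
Product: 33 8(17)-methylidene alcohol
Conditions: Zn, CH2Br2, TiCl4, THF/CH2Cl2, 0 °C → rt
Reagents that add atoms: dibromomethane, BrCBr
Why: Lombardo methylenation with the non-basic zinc/titanium methylene reagent converts the hindered, enolisable C8 ketone into the exocyclic alkene without epimerising C9 and without retro-aldol cleavage.

Step 22
Reactants: 33 exocyclic alkene
Product: 34 8,17-epoxide (oxygen on the H5 face)
Conditions: mCPBA, NaHCO3, CH2Cl2, 0 °C
Reagents that add atoms: 3-chloroperbenzoic acid, OOC(=O)c1cccc(Cl)c1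
Why: Prilezhaev epoxidation of the 1,1-disubstituted alkene from its equatorial face, opposite the syn-axial C20 methyl, puts the oxygen on the H5 face; the silylalkyne does not react.

Step 23
Reactants: 34 spiro-epoxide
Product: 35 6,8-diol (8-OH on the H5 face, C17 methyl on the C20 face)
Conditions: LiAlH4, THF, 0 °C → rt
Reagents that add atoms: none
Why: Hydride opens the epoxide at the primary carbon C17 (SN2) and leaves the tertiary C8–O bond, giving the equatorial 8-hydroxyl with an axial methyl.

Step 24
Reactants: 35 diol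
Product: 36 6-acetate
Conditions: Ac2O, pyridine, DMAP (cat.), CH2Cl2, rt
Reagents that add atoms: acetic anhydride, CC(=O)OC(C)=O
Why: Nucleophile-catalysed acylation takes the secondary 6-hydroxyl only, since the tertiary 8-hydroxyl does not react under these conditions.

Step 25
Reactants: 36 silyl-protected acetate
Product: 37 6-acetoxy-9-(but-3-ynyl) diol (free 8-OH and C18-OH)
Conditions: Bu4NF, AcOH, THF, rt
Reagents that add atoms: none
Why: Fluoride cleaves the alkynyl C–Si bond and the primary silyl ether, and the acetic acid buffer should suppress acetyl migration from O6 to O18.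

Step 26
Reactants: 37 terminal alkyne
Product: 38 target, (4S,5S,6R,8S,9S,10R)-6-acetoxylabda-13(16),14-diene-8,18-diol
Conditions: RuCl2(=CHPh)(PCy3)(H2IMes) (second-generation Grubbs catalyst, cat.), ethylene (1 atm), PhMe, 80 °C
Reagents that add atoms: ethylene, C=C
Why: Cross enyne metathesis of the terminal alkyne with ethylene gives the 2-substituted buta-1,3-diene (C13=C16 and C14=C15) directly, and the substrate has no other alkene.

Compound list
1 | 4-methylfuran-2(5H)-one | CC1=CC(=O)OC1 | starting material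
2 | (Z)-4-hydroxy-N-methoxy-N,3-dimethylbut-2-enamide | CON(C)C(=O)/C=C(/C)CO | intermediate
3 | (Z)-4-(tert-butyldimethylsilyloxy)-N-methoxy-N,3-dimethylbut-2-enamide | CON(C)C(=O)/C=C(/C)CO[Si](C)(C)C(C)(C)C | intermediate
4 | (Z)-4-(tert-butyldimethylsilyloxy)-3-methylbut-2-enal | O=C/C=C(/C)CO[Si](C)(C)C(C)(C)C | intermediate
5 | 2,2,6-trimethyl-4H-1,3-dioxin-4-one | CC1=CC(=O)OC(C)(C)O1 | starting material
6 | 2,2-dimethyl-6-methylidene-4-(trimethylsilyloxy)-6H-1,3-dioxine | C=C1C=C(O[Si](C)(C)C)OC(C)(C)O1 | intermediate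
7 | O-trimethylsilyl ether of 8 | CC1(C)OC(=O)C=C(C[C@@H](O[Si](C)(C)C)/C=C(/C)CO[Si](C)(C)C(C)(C)C)O1 | intermediate
8 | 6-[(2R,3Z)-5-(tert-butyldimethylsilyloxy)-2-hydroxy-4-methylpent-3-enyl]-2,2-dimethyl-4H-1,3-dioxin-4-one | CC1(C)OC(=O)C=C(C[C@@H](O)/C=C(/C)CO[Si](C)(C)C(C)(C)C)O1 | intermediate
9 | (5R,6Z)-8-(tert-butyldimethylsilyloxy)-5-hydroxy-7-methylocta-1,6-diene-1,3-dione (acylketene) | O=C=CC(=O)C[C@@H](O)/C=C(/C)CO[Si](C)(C)C(C)(C)C | intermediate
10 | (6R)-6-[(1Z)-3-(tert-butyldimethylsilyloxy)-2-methylprop-1-enyl]oxane-2,4-dione | O=C1CC(=O)C[C@H](/C=C(/C)CO[Si](C)(C)C(C)(C)C)O1 | intermediate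
11 | (2R)-2-[(1Z)-3-(tert-butyldimethylsilyloxy)-2-methylprop-1-enyl]-6-oxo-3,6-dihydro-2H-pyran-4-yl trifluoromethanesulfonate | O=C1C=C(OS(=O)(=O)C(F)(F)F)C[C@H](/C=C(/C)CO[Si](C)(C)C(C)(C)C)O1 | intermediate
12 | allyltributylstannane | C=CC[Sn](CCCC)(CCCC)CCCC | starting material
13 | (6R)-4-allyl-6-[(1Z)-3-(tert-butyldimethylsilyloxy)-2-methylprop-1-enyl]-5,6-dihydro-2H-pyran-2-one | O=C1C=C(CC=C)C[C@H](/C=C(/C)CO[Si](C)(C)C(C)(C)C)O1 | intermediate
14 | cyclic trimethylsilyl ketene acetal of 15 (C5=C6, C6–OSiMe3) | C[Si](C)(C)OC1=C[C@](C)(CC=C)C[C@H](/C=C(/C)CO[Si](C)(C)C(C)(C)C)O1 | intermediate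
15 | (4R,6R)-4-allyl-6-[(1Z)-3-(tert-butyldimethylsilyloxy)-2-methylprop-1-enyl]-4-methyltetrahydro-2H-pyran-2-one (allyl cis to the arm) | O=C1C[C@](C)(CC=C)C[C@H](/C=C(/C)CO[Si](C)(C)C(C)(C)C)O1 | intermediate
16 | cyclic tert-butyldimethylsilyl ketene acetal of 15 | CC(C)(C)[Si](C)(C)OC1=C[C@](C)(CC=C)C[C@H](/C=C(/C)CO[Si](C)(C)C(C)(C)C)O1 | intermediate
17 | tert-butyldimethylsilyl ester of 18 | C=CC[C@]1(C)CC=C[C@](C)(CO[Si](C)(C)C(C)(C)C)[C@H]1C(=O)O[Si](C)(C)C(C)(C)C | intermediate
18 | (1S,2S,6R)-6-allyl-2-(tert-butyldimethylsilyloxymethyl)-2,6-dimethylcyclohex-3-ene-1-carboxylic acid | C=CC[C@]1(C)CC=C[C@](C)(CO[Si](C)(C)C(C)(C)C)[C@H]1C(=O)O | intermediate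
19 | [(1S,2S,6R)-6-allyl-2-(tert-butyldimethylsilyloxymethyl)-2,6-dimethylcyclohex-3-en-1-yl]methanol | C=CC[C@]1(C)CC=C[C@](C)(CO[Si](C)(C)C(C)(C)C)[C@H]1CO | intermediate
20 | (1S,2S,6R)-6-allyl-2-(tert-butyldimethylsilyloxymethyl)-2,6-dimethylcyclohex-3-ene-1-carbaldehyde | C=CC[C@]1(C)CC=C[C@](C)(CO[Si](C)(C)C(C)(C)C)[C@H]1C=O | intermediate
21 | (1S,2S,6S)-2-(tert-butyldimethylsilyloxymethyl)-2,6-dimethyl-6-(2-oxopropyl)cyclohex-3-ene-1-carbaldehyde | CC(=O)C[C@]1(C)CC=C[C@](C)(CO[Si](C)(C)C(C)(C)C)[C@H]1C=O | intermediate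
22 | (1S,2S,6S)-2-(tert-butyldimethylsilyloxymethyl)-2,6-dimethyl-6-(2-oxopropyl)cyclohexane-1-carbaldehyde | CC(=O)C[C@]1(C)CCC[C@](C)(CO[Si](C)(C)C(C)(C)C)[C@H]1C=O | intermediate
23 | trans-fused 6-hydroxy-8-ketone without C9 chain (aldol; 6-OH and CH2OSi on the H5 face) | O=C1C[C@@H](O)[C@@H]2[C@@](C)(CO[Si](C)(C)C(C)(C)C)CCC[C@@]2(C)C1 | intermediate
24 | trans-fused enone: 4-(tert-butyldimethylsilyloxymethyl)-4,10-dimethyldecal-6-en-8-one (labdane locants; H5 trans to C20, CH2OSi on the H5 face) | O=C1C=C[C@@H]2[C@@](C)(CO[Si](C)(C)C(C)(C)C)CCC[C@@]2(C)C1 | intermediate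
25 | 6,7-epoxide of 24 (oxirane on the H5 face) | O=C1[C@H]2O[C@H]2[C@@H]3[C@@](C)(CO[Si](C)(C)C(C)(C)C)CCC[C@@]3(C)C1 | intermediate
26 | 4-(trimethylsilyl)but-3-yn-1-ol | C[Si](C)(C)C#CCCO | starting material
27 | 4-(trimethylsilyl)but-3-ynyl trifluoromethanesulfonate | C[Si](C)(C)C#CCCOS(=O)(=O)C(F)(F)F | intermediate
28 | lithium C8–C9 enolate of 25 | [Li+].[O-]C=1[C@H]2O[C@H]2[C@@H]3[C@@](C)(CO[Si](C)(C)C(C)(C)C)CCC[C@@]3(C)C=1 | intermediate
29 | 25 with a 4-(trimethylsilyl)but-3-ynyl chain on C9, chain on the H5 face (trans to C20) | O=C1[C@H]2O[C@H]2[C@@H]3[C@@](C)(CO[Si](C)(C)C(C)(C)C)CCC[C@@]3(C)[C@H]1CCC#C[Si](C)(C)C | intermediate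
30 | potassium C8–C9 enolate of 29 | [K+].[O-]C=1[C@H]2O[C@H]2[C@@H]3[C@@](C)(CO[Si](C)(C)C(C)(C)C)CCC[C@@]3(C)C=1CCC#C[Si](C)(C)C | intermediate
31 | C9 epimer of 29: chain on the C20 face (cis to C20), H9 on the H5 face | O=C1[C@H]2O[C@H]2[C@@H]3[C@@](C)(CO[Si](C)(C)C(C)(C)C)CCC[C@@]3(C)[C@@H]1CCC#C[Si](C)(C)C | intermediate
32 | 6-hydroxy-8-ketone with C9 chain (6-OH on the H5 face, chain cis to C20) | O=C1C[C@@H](O)[C@@H]2[C@@](C)(CO[Si](C)(C)C(C)(C)C)CCC[C@@]2(C)[C@@H]1CCC#C[Si](C)(C)C | intermediate
33 | 8(17)-methylidene analogue of 32 (6-OH retained) | C=C1C[C@@H](O)[C@@H]2[C@@](C)(CO[Si](C)(C)C(C)(C)C)CCC[C@@]2(C)[C@@H]1CCC#C[Si](C)(C)C | intermediate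
34 | 8,17-epoxide of 33 (oxygen on the H5 face, C17 on the C20 face) | C1O[C@]12C[C@@H](O)[C@@H]3[C@@](C)(CO[Si](C)(C)C(C)(C)C)CCC[C@@]3(C)[C@@H]2CCC#C[Si](C)(C)C | intermediate
35 | 6,8-diol (8-OH on the H5 face, C17 methyl on the C20 face; C18 silyl ether, silylalkyne) | C[C@]1(O)C[C@@H](O)[C@@H]2[C@@](C)(CO[Si](C)(C)C(C)(C)C)CCC[C@@]2(C)[C@@H]1CCC#C[Si](C)(C)C | intermediate
36 | 6-acetate of 35 | C[C@]1(O)C[C@@H](OC(C)=O)[C@@H]2[C@@](C)(CO[Si](C)(C)C(C)(C)C)CCC[C@@]2(C)[C@@H]1CCC#C[Si](C)(C)C | intermediate
37 | 6-acetoxy-9-(but-3-ynyl) diol: 36 without both silyl groups | C[C@]1(O)C[C@@H](OC(C)=O)[C@@H]2[C@@](C)(CO)CCC[C@@]2(C)[C@@H]1CCC#C | intermediate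
38 | (4S,5S,6R,8S,9S,10R)-6-acetoxylabda-13(16),14-diene-8,18-diol (ent-labdane series) | C=CC(=C)CC[C@H]1[C@]2(C)CCC[C@](C)(CO)[C@H]2[C@H](OC(C)=O)C[C@]1(C)O | target

Total step count: 26. Longest linear sequence: 24 steps (steps 1–3, 5–16 and 18–26, from 1 to 38).

Steps most likely to fail

Step 10. The ketene acetal may be lost by ionisation of the allylic C2–O bond, C-silylation or hydrolysis before the congested C4–C5 bond can form, since this bond joins a fully substituted alkene terminus to a carbon next to quaternary C10. The fallback uses the thermal Claisen rearrangement of the cyclic enol ether in place of the enolate. It sets out from 15: reduction with iBu2AlH (CH2Cl2, −78 °C) should give the lactol (4R,6R)-4-allyl-6-[(1Z)-3-(tert-butyldimethylsilyloxy)-2-methylprop-1-enyl]-4-methyltetrahydro-2H-pyran-2-ol F1. MsCl and Et3N should convert it into the anomeric methanesulfonate F2, which eliminates in the same flask to the 2-alkenyl-3,4-dihydro-2H-pyran F3. Heating F3 (xylenes, 160–180 °C, sealed, base-washed glass) should drive the same tether-enforced boat [3,3] shift and give the C6 aldehyde directly. The fallback comes back to the route at 20, so steps 11 and 12 are not needed.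

Step 18. At the neopentyl-type C9 the lithium enolate may react on oxygen, cause elimination of the triflate, or attack its own oxirane instead of undergoing C-alkylation. The fallback alkylates before the epoxide exists and sets out from 24. Kinetic deprotonation (LiN(iPr)2, THF, −78 °C) should give the cross-conjugated lithium dienolate F4, a softer and better C-nucleophile, which is alkylated with 27 to the C9-alkylated enone F5. Nucleophilic epoxidation under aprotic conditions that spare the alkynylsilane (t-BuOOH, DBU, CH2Cl2) should then give the epoxy ketone, and the fallback comes back to the route at 29.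

Step 19. The amide base may not reach the shielded C9–H, or the proton may enter with poor facial discrimination, so that the chain stays trans to C20. The fallback makes the enol derivative under equilibrating soft-enolisation conditions and releases the enolate from it; it sets out from 29. Me3SiOTf and Et3N (CH2Cl2, 0 °C) should give the only possible enol ether, the C8–C9 trimethylsilyl enol ether F6. KOtBu (THF, −40 °C) should cleave its O–Si bond to the potassium enolate, so the fallback comes back to the route at 30, which is protonated at −78 °C (AcOH, or a bulkier acid such as 2,6-di-tert-butyl-4-methylphenol) to 31.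

Further compounds
F1 | step 10 | (4R,6R)-4-allyl-6-[(1Z)-3-(tert-butyldimethylsilyloxy)-2-methylprop-1-enyl]-4-methyltetrahydro-2H-pyran-2-ol (anomers) | OC1C[C@](C)(CC=C)C[C@H](/C=C(/C)CO[Si](C)(C)C(C)(C)C)O1
F2 | step 10 | anomeric methanesulfonate of F1 | CS(=O)(=O)OC1C[C@](C)(CC=C)C[C@H](/C=C(/C)CO[Si](C)(C)C(C)(C)C)O1
F3 | step 10 | (2R,4R)-4-allyl-2-[(1Z)-3-(tert-butyldimethylsilyloxy)-2-methylprop-1-enyl]-4-methyl-3,4-dihydro-2H-pyran | C1=C[C@](C)(CC=C)C[C@H](/C=C(/C)CO[Si](C)(C)C(C)(C)C)O1
F4 | step 18 | lithium cross-conjugated dienolate of 24 (C8–O, C8=C9, C6=C7) | [Li+].[O-]C=1C=C[C@@H]2[C@@](C)(CO[Si](C)(C)C(C)(C)C)CCC[C@@]2(C)C=1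
F5 | step 18 | 24 with a 4-(trimethylsilyl)but-3-ynyl chain on C9 (chain on the H5 face) | O=C1C=C[C@@H]2[C@@](C)(CO[Si](C)(C)C(C)(C)C)CCC[C@@]2(C)[C@H]1CCC#C[Si](C)(C)C
F6 | step 19 | C8–C9 trimethylsilyl enol ether of 29 | C[Si](C)(C)OC=1[C@H]2O[C@H]2[C@@H]3[C@@](C)(CO[Si](C)(C)C(C)(C)C)CCC[C@@]3(C)C=1CCC#C[Si](C)(C)C
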